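**Retrosynthetic overview**
1. The target, (all-E,3R,3'R,6'R)-3,19,3'-trihydroxy-7,8-dihydro-β,ε-caroten-8-one, is cut at C11=C12 and C11'=C12' (two Wittig olefinations) into a ring-A C15 phosphonium salt, the C10 trienedial and a ring-B keto-enal.
2. Ring A (ε-ring, C1'–C6') is closed by forming C1'–C6' in a proton-initiated cation–olefin cyclisation of an acyclic enoate. The enabling feature is that gem-dimethyl C1' (a tertiary cation site) stands 1,6 to C6', C5' carries a methyl (Markovnikov cation, then the 4',5'-olefin), and the C3' carbinol lies 1,3 to C1' and 1,4 to C6', so a chair relays its configuration to C6'.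
3. The three carbons and the stereocentre of (R)-epichlorohydrin become C2'–C3'–C4' and C3' of ring A; the ring ester carbon (C7') is then grown to the C15 salt.
4. Ring B comes intact from (4R,6R)-actinol; its C8 ketone and C9 hydroxymethyl enone are unmasked from a 2,3-disubstituted furan (furan C2 = C8, C3 = C9, C5 = C11).
5. Ring order: ring B is pre-formed, ring A is formed in step 5, the temporary furan is attached and opened in steps 19–21; assembly is C15 + C10 (steps 11–13), then C25 + C15 (step 22) and desilylation (step 23).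

Key step: step 5

Remark: carotenoid locants are used in the text (primed = ring-A half); TIPS = triisopropylsilyl, TBS = tert-butyldimethylsilyl; (R)-epichlorohydrin, (4R,6R)-actinol, furan-3-ylmethanol and the C10 trienedial are assumed to be commercial.

**Route**

Step 1
Reactants: 1 (R)-epichlorohydrin
Product: 2 (R)-1-chloro-4-methylpent-4-en-2-ol
Conditions: CH2=C(CH3)MgBr, CuI (10 mol%), THF, −40 → −20 °C
Reagents that add atoms: isopropenylmagnesium bromide, C=C(C)[Mg]Br
Why: Copper-catalysed Grignard opening of the epoxide at its unsubstituted carbon should outrun attack at C–Cl and leaves the stereocentre (the future C3') untouched.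

Step 2
Reactants: 2 (R)-1-chloro-4-methylpent-4-en-2-ol
Product: 4 (R)-2-methylhept-1-en-6-yn-4-ol, via epoxide 3 (not isolated)
Conditions: HC≡CLi·H2NCH2CH2NH2 (3 equiv), DMSO, 0 °C → rt
Reagents that add atoms: lithium acetylide ethylenediamine complex, [Li]C#C.NCCN
Why: The alkoxide should close to the terminal epoxide (intramolecular Williamson reaction) and acetylide should open it at CH2 (SN2), so the carbinol centre is never a reacting carbon and keeps its configuration.

Step 3
Reactants: 4 (R)-2-methylhept-1-en-6-yn-4-ol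
Product: 5 (R)-triisopropyl[(2-methylhept-1-en-6-yn-4-yl)oxy]silane
Conditions: i-Pr3SiOTf, 2,6-lutidine, CH2Cl2, 0 °C
Reagents that add atoms: triisopropylsilyl trifluoromethanesulfonate, CC(C)[Si](OS(=O)(=O)C(F)(F)F)(C(C)C)C(C)C
Why: Silylation with the silyl triflate gives a bulky, non-participating, weakly basic ether that should survive organoaluminium reagents and anhydrous acid and later bias the chair of the key step.

Step 4
Reactants: 5 (R)-triisopropyl[(2-methylhept-1-en-6-yn-4-yl)oxy]silane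
Product: 7 methyl (2E,5R)-3,7-dimethyl-5-(triisopropylsilyloxy)octa-2,7-dienoate, via alkenylalane 6 (not isolated)
Conditions: Me3Al, Cp2ZrCl2 (0.25 equiv), CH2Cl2, 0 °C → rt; ClCO2Me, 0 °C → rt
Reagents that add atoms: trimethylaluminium, C[Al](C)C; methyl chloroformate, COC(=O)Cl
Why: Zirconium-catalysed carboalumination (Negishi carboalumination) adds CH3 and Al syn across the terminal alkyne with Al at the terminus, and acylation of the alkenylalane with retention should give the (E)-β-methyl enoate, the 1,1-disubstituted olefin being inert to carbometalation.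

Step 5
Reactants: 7 methyl (2E,5R)-3,7-dimethyl-5-(triisopropylsilyloxy)octa-2,7-dienoate
Product: 8 methyl (1R,4R)-2,6,6-trimethyl-4-(triisopropylsilyloxy)cyclohex-2-ene-1-carboxylate
Conditions: MeSO3H (3 equiv), CH2Cl2, −20 → 0 °C
Reagents that add atoms: none
Why: The acid protonates the only basic C=C (the 1,1-disubstituted C1'=CH2; the conjugated enoate olefin is not C-protonated) to the tertiary C1' cation, which C6' of the enoate captures in a Markovnikov 6-endo-trig cation–olefin closure (C1'–C6' bond, ring A) to the tertiary C5' cation, and loss of H-4' gives the 4',5'-olefin. The closest known reaction type is the acid cyclisation of geranic acid or methyl geranate to α-cyclogeranic acid or its ester (and of pseudoionone to α-ionone). Ring A closes through a chair in which the bulky C3' silyloxy group is equatorial (axial it would meet the developing axial C1' methyl) and the (E)-enoate geometry puts CO2CH3 equatorial on C6', so C3' relays to C6' and the 3',6'-trans (1R,4R) isomer should form. The step needs one protonatable olefin (secured by the enoate conjugation), proton loss from C4' (H-6' is α to the ester, hindered and poorly hyperconjugating; an exocyclic isomer would re-protonate and funnel to the endocyclic trisubstituted olefin; the allylic oxygen slows drift to the conjugated isomer) and an O-substituent that neither participates nor ionises (hence the silyl ether under anhydrous acid).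

Step 6
Reactants: 8 methyl (1R,4R)-2,6,6-trimethyl-4-(triisopropylsilyloxy)cyclohex-2-ene-1-carboxylate
Product: 9 [(1R,4R)-2,6,6-trimethyl-4-(triisopropylsilyloxy)cyclohex-2-en-1-yl]methanol
Conditions: i-Bu2AlH (2.5 equiv), CH2Cl2, −78 → 0 °C
Reagents that add atoms: none
Why: Hydride reduction of the hindered ester to the primary alcohol should proceed without touching the silyl ether, the olefin or the C6' centre.

Step 7
Reactants: 9 [(1R,4R)-2,6,6-trimethyl-4-(triisopropylsilyloxy)cyclohex-2-en-1-yl]methanol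
Product: 10 (1R,4R)-2,6,6-trimethyl-4-(triisopropylsilyloxy)cyclohex-2-ene-1-carbaldehyde
Conditions: Dess–Martin periodinane, NaHCO3, CH2Cl2, 0 °C → rt
Reagents that add atoms: none
Why: Buffered Dess–Martin oxidation is non-basic and non-acidic, so the β,γ-unsaturated aldehyde should form without epimerisation at C6' or olefin migration.

Step 8
Reactants: 10 (1R,4R)-2,6,6-trimethyl-4-(triisopropylsilyloxy)cyclohex-2-ene-1-carbaldehyde
Product: 11 (3E)-4-[(1R,4R)-2,6,6-trimethyl-4-(triisopropylsilyloxy)cyclohex-2-en-1-yl]but-3-en-2-one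
Conditions: CH3C(O)CH2P(O)(OCH3)2, LiCl, i-Pr2NEt, CH3CN, rt
Reagents that add atoms: dimethyl (2-oxopropyl)phosphonate, COP(=O)(CC(C)=O)OC
Why: Horner–Wadsworth–Emmons olefination with a β-ketophosphonate under LiCl/amine conditions is E-selective and mild enough that the α-stereocentre of the aldehyde should not enolise, giving the silyl ether of (3R,6R)-3-hydroxy-α-ionone.

Step 9
Reactants: 11 (3E)-4-[(1R,4R)-2,6,6-trimethyl-4-(triisopropylsilyloxy)cyclohex-2-en-1-yl]but-3-en-2-one
Product: 12 (1E)-3-methyl-1-[(1R,4R)-2,6,6-trimethyl-4-(triisopropylsilyloxy)cyclohex-2-en-1-yl]penta-1,4-dien-3-ol (both C3 epimers)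
Conditions: CH2=CHMgBr, THF, −20 → 0 °C
Reagents that add atoms: vinylmagnesium bromide, C=C[Mg]Br
Why: Vinyl Grignard 1,2-addition to the ionone-type enone is standard, and the new carbinol centre need not be controlled because it is erased in step 10.

Step 10
Reactants: 12 (1E)-3-methyl-1-[(1R,4R)-2,6,6-trimethyl-4-(triisopropylsilyloxy)cyclohex-2-en-1-yl]penta-1,4-dien-3-ol
Product: 13 [(2E,4E)-3-methyl-5-[(1R,4R)-2,6,6-trimethyl-4-(triisopropylsilyloxy)cyclohex-2-en-1-yl]penta-2,4-dien-1-yl]triphenylphosphonium bromide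
Conditions: PPh3·HBr, CH3OH/CH2Cl2, 0 °C → rt
Reagents that add atoms: triphenylphosphine hydrobromide, [Br-].[PH+](c1ccccc1)(c1ccccc1)c1ccccc1
Why: Ionisation of the tertiary bis-allylic carbinol to a pentadienyl cation and capture by PPh3 at the primary terminus (SN1 with allylic transposition, as for vinyl-ionol-type carbinols) should give the conjugated C15 Wittig salt, the 2E isomer being purified by crystallisation.

Step 11
Reactants: 13 the C15 phosphonium bromide of step 10; 14 (2E,4E,6E)-2,7-dimethylocta-2,4,6-trienedial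
Product: 15 (2E,4E,6E,8E,10E,12E)-2,7,11-trimethyl-13-[(1R,4R)-2,6,6-trimethyl-4-(triisopropylsilyloxy)cyclohex-2-en-1-yl]trideca-2,4,6,8,10,12-hexaenal
Conditions: 14 (2.5 equiv), 1,2-epoxybutane, EtOH, 75 °C
Reagents that add atoms: none
Why: Wittig olefination under neutral epoxide-mediated conditions with excess dialdehyde should give the mono-condensation product, the hindered Z olefin relaxing to E at the reaction temperature.

Step 12
Reactants: 15 the C25 aldehyde of step 11
Product: 16 (2E,4E,6E,8E,10E,12E)-2,7,11-trimethyl-13-[(1R,4R)-2,6,6-trimethyl-4-(triisopropylsilyloxy)cyclohex-2-en-1-yl]trideca-2,4,6,8,10,12-hexaen-1-ol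
Conditions: NaBH4, CH3OH/CH2Cl2, 0 °C
Reagents that add atoms: none
Why: Borohydride 1,2-reduction of a polyenal to the allylic alcohol is selective and leaves polyene and silyl ether untouched.

Step 13
Reactants: 16 the C25 alcohol of step 12
Product: 17 [(2E,4E,6E,8E,10E,12E)-2,7,11-trimethyl-13-[(1R,4R)-2,6,6-trimethyl-4-(triisopropylsilyloxy)cyclohex-2-en-1-yl]trideca-2,4,6,8,10,12-hexaen-1-yl]triphenylphosphonium bromide
Conditions: PPh3·HBr, CH3OH/CH2Cl2, 0 °C → rt
Reagents that add atoms: triphenylphosphine hydrobromide, [Br-].[PH+](c1ccccc1)(c1ccccc1)c1ccccc1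
Why: The polyenyl alcohol should ionise under the mild acid and the delocalised cation be trapped by PPh3 at the terminal carbon, as in the conversion of retinol into its phosphonium salt.

Step 14
Reactants: 18 (4R,6R)-4-hydroxy-2,2,6-trimethylcyclohexan-1-one (actinol)
Product: 19 (4R,6R)-4-(tert-butyldimethylsilyloxy)-2,2,6-trimethylcyclohexan-1-one
Conditions: TBSCl, imidazole, DMF, rt
Reagents that add atoms: tert-butyl(chloro)dimethylsilane, CC(C)(C)[Si](C)(C)Cl
Why: Standard silylation protects the C3 hydroxyl, whose configuration is the one required in ring B.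

Step 15
Reactants: 19 (4R,6R)-4-(tert-butyldimethylsilyloxy)-2,2,6-trimethylcyclohexan-1-one
Product: 21 (4R)-4-(tert-butyldimethylsilyloxy)-2,6,6-trimethylcyclohex-1-en-1-yl trifluoromethanesulfonate, via lithium enolate 20 (not isolated)
Conditions: LDA, THF, −78 °C; PhNTf2, −78 °C → rt
Reagents that add atoms: N-phenylbis(trifluoromethanesulfonimide), O=S(=O)(N(c1ccccc1)S(=O)(=O)C(F)(F)F)C(F)(F)F
Why: Only one α-carbon bears a hydrogen (the other is quaternary), so enolisation and O-triflation should fix the tetrasubstituted C5=C6 olefin of ring B unambiguously.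

Step 16
Reactants: 21 (4R)-4-(tert-butyldimethylsilyloxy)-2,6,6-trimethylcyclohex-1-en-1-yl trifluoromethanesulfonate
Product: 22 methyl (4R)-4-(tert-butyldimethylsilyloxy)-2,6,6-trimethylcyclohex-1-ene-1-carboxylate
Conditions: Pd(OAc)2 (5 mol%), PPh3, Et3N, CH3OH, DMF, CO (1 atm), 60 °C
Reagents that add atoms: carbon monoxide, [C-]#[O+]; methanol, CO
Why: Palladium-catalysed alkoxycarbonylation of the enol triflate (oxidative addition, CO insertion, methanolysis) should install C7 on the hindered vinyl carbon.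

Step 17
Reactants: 22 methyl (4R)-4-(tert-butyldimethylsilyloxy)-2,6,6-trimethylcyclohex-1-ene-1-carboxylate
Product: 23 [(4R)-4-(tert-butyldimethylsilyloxy)-2,6,6-trimethylcyclohex-1-en-1-yl]methanol
Conditions: i-Bu2AlH (2.5 equiv), CH2Cl2, −78 → 0 °C
Reagents that add atoms: none
Why: 1,2-Reduction of the twisted, hindered enoate should give the allylic alcohol cleanly.

Step 18
Reactants: 23 [(4R)-4-(tert-butyldimethylsilyloxy)-2,6,6-trimethylcyclohex-1-en-1-yl]methanol
Product: 24 {[(1R)-4-(bromomethyl)-3,5,5-trimethylcyclohex-3-en-1-yl]oxy}(tert-butyl)dimethylsilane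
Conditions: CBr4, PPh3, CH2Cl2, 0 °C
Reagents that add atoms: carbon tetrabromide, BrC(Br)(Br)Br
Why: The Appel reaction converts the primary allylic alcohol into the bromide under neutral conditions that spare the silyl ether; the bromide is used directly.

Step 19
Reactants: 24 the allylic bromide of step 18; 25 furan-3-ylmethanol
Product: 27 [2-{[(4R)-4-(tert-butyldimethylsilyloxy)-2,6,6-trimethylcyclohex-1-en-1-yl]methyl}furan-3-yl]methanol, via dilithiofuran 26 (not isolated)
Conditions: 25, n-BuLi (2.2 equiv), THF, −78 → 0 °C; then 24, −78 °C → rt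
Reagents that add atoms: none
Why: The lithium alkoxide directs the second lithiation to furan C2 (ortho-lithiation), and the 2-furyllithium should displace the primary allylic bromide (SN2) to form C7–C8, the furan serving as a masked cis-4-oxo-2-enal.

Step 20
Reactants: 27 the furylmethanol of step 19
Product: 28 tert-butyl{[2-{[(4R)-4-(tert-butyldimethylsilyloxy)-2,6,6-trimethylcyclohex-1-en-1-yl]methyl}furan-3-yl]methoxy}dimethylsilane
Conditions: TBSCl, imidazole, DMF, rt
Reagents that add atoms: tert-butyl(chloro)dimethylsilane, CC(C)(C)[Si](C)(C)Cl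
Why: Silylation of the primary alcohol (future C19–OH) prevents lactol and furan formation once the cis-related C11 aldehyde is unveiled.

Step 21
Reactants: 28 the bis-silyl furan of step 20
Product: 31 (2E)-3-[(tert-butyldimethylsilyloxy)methyl]-5-[(4R)-4-(tert-butyldimethylsilyloxy)-2,6,6-trimethylcyclohex-1-en-1-yl]-4-oxopent-2-enal, via endoperoxide 29 (not isolated), via Z-keto-enal 30 (not isolated)
Conditions: O2, hν, tetraphenylporphyrin (cat.), CH2Cl2, −78 °C; Me2S, −78 °C → rt; I2 (cat.), rt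
Reagents that add atoms: oxygen, O=O
Why: [4+2] cycloaddition of singlet oxygen across furan C2/C5 (expected to be faster than the ene reaction of the hindered ring-B olefin), reduction of the endoperoxide by Me2S to the cis-enedione and iodine-catalysed equilibration should give the more stable (E)-4-oxo-enal with C8 and C11 trans.

Step 22
Reactants: 17 the C25 phosphonium bromide of step 13; 31 the keto-enal of step 21
Product: 32 (all-E,3R,3'R,6'R)-3,19-bis(tert-butyldimethylsilyloxy)-3'-(triisopropylsilyloxy)-7,8-dihydro-β,ε-caroten-8-one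
Conditions: 1,2-epoxybutane, EtOH/CH2Cl2, 70 °C
Reagents that add atoms: none
Why: Wittig olefination under neutral epoxide-mediated conditions should take the aldehyde in preference to the hindered C8 ketone without enolising C7, and at this temperature the hindered 11Z olefin relaxes to the all-E polyene.

Step 23
Reactants: 32 the tris-silyl ether of step 22
Product: 33 (all-E,3R,3'R,6'R)-3,19,3'-trihydroxy-7,8-dihydro-β,ε-caroten-8-one (siphonaxanthin)
Conditions: Bu4NF, AcOH, THF, rt → 40 °C
Reagents that add atoms: none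
Why: Fluoride cleaves the three Si–O bonds while acetic acid buffers the alkoxides, so the C7-enolisable β,γ-unsaturated ketone and the allylic 3'-alcohol should survive to give the target.

**Compound list**
1 | (R)-epichlorohydrin | C1[C@@H](O1)CCl | starting material
2 | (R)-1-chloro-4-methylpent-4-en-2-ol | C=C(C)C[C@@H](O)CCl | intermediate
3 | (R)-2-(2-methylprop-2-en-1-yl)oxirane | C=C(C)C[C@@H]1CO1 | intermediate (not isolated)
4 | (R)-2-methylhept-1-en-6-yn-4-ol | C=C(C)C[C@@H](O)CC#C | intermediate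
5 | (R)-triisopropyl[(2-methylhept-1-en-6-yn-4-yl)oxy]silane | C=C(C)C[C@@H](O[Si](C(C)C)(C(C)C)C(C)C)CC#C | intermediate
6 | dimethyl[(1E,4R)-2,6-dimethyl-4-(triisopropylsilyloxy)hepta-1,6-dien-1-yl]alumane | C=C(C)C[C@@H](O[Si](C(C)C)(C(C)C)C(C)C)C/C(C)=C/[Al](C)C | intermediate (not isolated)
7 | methyl (2E,5R)-3,7-dimethyl-5-(triisopropylsilyloxy)octa-2,7-dienoate | C=C(C)C[C@@H](O[Si](C(C)C)(C(C)C)C(C)C)C/C(C)=C/C(=O)OC | intermediate
8 | methyl (1R,4R)-2,6,6-trimethyl-4-(triisopropylsilyloxy)cyclohex-2-ene-1-carboxylate | CC1=C[C@H](O[Si](C(C)C)(C(C)C)C(C)C)CC(C)(C)[C@H]1C(=O)OC | intermediate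
9 | [(1R,4R)-2,6,6-trimethyl-4-(triisopropylsilyloxy)cyclohex-2-en-1-yl]methanol | CC1=C[C@H](O[Si](C(C)C)(C(C)C)C(C)C)CC(C)(C)[C@H]1CO | intermediate
10 | (1R,4R)-2,6,6-trimethyl-4-(triisopropylsilyloxy)cyclohex-2-ene-1-carbaldehyde | CC1=C[C@H](O[Si](C(C)C)(C(C)C)C(C)C)CC(C)(C)[C@H]1C=O | intermediate
11 | (3E)-4-[(1R,4R)-2,6,6-trimethyl-4-(triisopropylsilyloxy)cyclohex-2-en-1-yl]but-3-en-2-one | CC1=C[C@H](O[Si](C(C)C)(C(C)C)C(C)C)CC(C)(C)[C@H]1/C=C/C(C)=O | intermediate
12 | (1E)-3-methyl-1-[(1R,4R)-2,6,6-trimethyl-4-(triisopropylsilyloxy)cyclohex-2-en-1-yl]penta-1,4-dien-3-ol (C3 epimers) | CC1=C[C@H](O[Si](C(C)C)(C(C)C)C(C)C)CC(C)(C)[C@H]1/C=C/C(C)(O)C=C | intermediate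
13 | [(2E,4E)-3-methyl-5-[(1R,4R)-2,6,6-trimethyl-4-(triisopropylsilyloxy)cyclohex-2-en-1-yl]penta-2,4-dien-1-yl]triphenylphosphonium bromide | CC1=C[C@H](O[Si](C(C)C)(C(C)C)C(C)C)CC(C)(C)[C@H]1/C=C/C(C)=C/C[P+](c1ccccc1)(c1ccccc1)c1ccccc1.[Br-] | intermediate
14 | (2E,4E,6E)-2,7-dimethylocta-2,4,6-trienedial | O=C/C(C)=C/C=C/C=C(C)/C=O | starting material
15 | (2E,4E,6E,8E,10E,12E)-2,7,11-trimethyl-13-[(1R,4R)-2,6,6-trimethyl-4-(triisopropylsilyloxy)cyclohex-2-en-1-yl]trideca-2,4,6,8,10,12-hexaenal | CC1=C[C@H](O[Si](C(C)C)(C(C)C)C(C)C)CC(C)(C)[C@H]1/C=C/C(C)=C/C=C/C(C)=C/C=C/C=C(C)/C=O | intermediate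
16 | (2E,4E,6E,8E,10E,12E)-2,7,11-trimethyl-13-[(1R,4R)-2,6,6-trimethyl-4-(triisopropylsilyloxy)cyclohex-2-en-1-yl]trideca-2,4,6,8,10,12-hexaen-1-ol | CC1=C[C@H](O[Si](C(C)C)(C(C)C)C(C)C)CC(C)(C)[C@H]1/C=C/C(C)=C/C=C/C(C)=C/C=C/C=C(C)/CO | intermediate
17 | [(2E,4E,6E,8E,10E,12E)-2,7,11-trimethyl-13-[(1R,4R)-2,6,6-trimethyl-4-(triisopropylsilyloxy)cyclohex-2-en-1-yl]trideca-2,4,6,8,10,12-hexaen-1-yl]triphenylphosphonium bromide | CC1=C[C@H](O[Si](C(C)C)(C(C)C)C(C)C)CC(C)(C)[C@H]1/C=C/C(C)=C/C=C/C(C)=C/C=C/C=C(C)/C[P+](c1ccccc1)(c1ccccc1)c1ccccc1.[Br-] | intermediate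
18 | (4R,6R)-4-hydroxy-2,2,6-trimethylcyclohexan-1-one (actinol) | O=C1[C@H](C)C[C@@H](O)CC1(C)C | starting material
19 | (4R,6R)-4-(tert-butyldimethylsilyloxy)-2,2,6-trimethylcyclohexan-1-one | O=C1[C@H](C)C[C@@H](O[Si](C)(C)C(C)(C)C)CC1(C)C | intermediate
20 | lithium (4R)-4-(tert-butyldimethylsilyloxy)-2,6,6-trimethylcyclohex-1-en-1-olate | [Li]OC1=C(C)C[C@@H](O[Si](C)(C)C(C)(C)C)CC1(C)C | intermediate (not isolated)
21 | (4R)-4-(tert-butyldimethylsilyloxy)-2,6,6-trimethylcyclohex-1-en-1-yl trifluoromethanesulfonate | FC(F)(F)S(=O)(=O)OC1=C(C)C[C@@H](O[Si](C)(C)C(C)(C)C)CC1(C)C | intermediate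
22 | methyl (4R)-4-(tert-butyldimethylsilyloxy)-2,6,6-trimethylcyclohex-1-ene-1-carboxylate | COC(=O)C1=C(C)C[C@@H](O[Si](C)(C)C(C)(C)C)CC1(C)C | intermediate
23 | [(4R)-4-(tert-butyldimethylsilyloxy)-2,6,6-trimethylcyclohex-1-en-1-yl]methanol | OCC1=C(C)C[C@@H](O[Si](C)(C)C(C)(C)C)CC1(C)C | intermediate
24 | {[(1R)-4-(bromomethyl)-3,5,5-trimethylcyclohex-3-en-1-yl]oxy}(tert-butyl)dimethylsilane | BrCC1=C(C)C[C@@H](O[Si](C)(C)C(C)(C)C)CC1(C)C | intermediate
25 | furan-3-ylmethanol | OCc1ccoc1 | starting material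
26 | lithium (2-lithiofuran-3-yl)methanolate | [Li]OCc1ccoc1[Li] | intermediate (not isolated)
27 | [2-{[(4R)-4-(tert-butyldimethylsilyloxy)-2,6,6-trimethylcyclohex-1-en-1-yl]methyl}furan-3-yl]methanol | OCc1ccoc1CC1=C(C)C[C@@H](O[Si](C)(C)C(C)(C)C)CC1(C)C | intermediate
28 | tert-butyl{[2-{[(4R)-4-(tert-butyldimethylsilyloxy)-2,6,6-trimethylcyclohex-1-en-1-yl]methyl}furan-3-yl]methoxy}dimethylsilane | CC(C)(C)[Si](C)(C)OCc1ccoc1CC1=C(C)C[C@@H](O[Si](C)(C)C(C)(C)C)CC1(C)C | intermediate
29 | 6-[(tert-butyldimethylsilyloxy)methyl]-1-{[(4R)-4-(tert-butyldimethylsilyloxy)-2,6,6-trimethylcyclohex-1-en-1-yl]methyl}-2,3,7-trioxabicyclo[2.2.1]hept-5-ene (bridgehead epimers) | CC(C)(C)[Si](C)(C)OCC1=CC2OOC1(CC3=C(C)C[C@@H](O[Si](C)(C)C(C)(C)C)CC3(C)C)O2 | intermediate (not isolated)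
30 | (2Z)-3-[(tert-butyldimethylsilyloxy)methyl]-5-[(4R)-4-(tert-butyldimethylsilyloxy)-2,6,6-trimethylcyclohex-1-en-1-yl]-4-oxopent-2-enal | O=C/C=C(/CO[Si](C)(C)C(C)(C)C)C(=O)CC1=C(C)C[C@@H](O[Si](C)(C)C(C)(C)C)CC1(C)C | intermediate (not isolated)
31 | (2E)-3-[(tert-butyldimethylsilyloxy)methyl]-5-[(4R)-4-(tert-butyldimethylsilyloxy)-2,6,6-trimethylcyclohex-1-en-1-yl]-4-oxopent-2-enal | O=C/C=C(\CO[Si](C)(C)C(C)(C)C)C(=O)CC1=C(C)C[C@@H](O[Si](C)(C)C(C)(C)C)CC1(C)C | intermediate
32 | (all-E,3R,3'R,6'R)-3,19-bis(tert-butyldimethylsilyloxy)-3'-(triisopropylsilyloxy)-7,8-dihydro-β,ε-caroten-8-one | CC1=C[C@H](O[Si](C(C)C)(C(C)C)C(C)C)CC(C)(C)[C@H]1/C=C/C(C)=C/C=C/C(C)=C/C=C/C=C(C)/C=C/C=C(\CO[Si](C)(C)C(C)(C)C)C(=O)CC1=C(C)C[C@@H](O[Si](C)(C)C(C)(C)C)CC1(C)C | intermediate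
33 | (all-E,3R,3'R,6'R)-3,19,3'-trihydroxy-7,8-dihydro-β,ε-caroten-8-one (siphonaxanthin) | CC1=C[C@H](O)CC(C)(C)[C@H]1/C=C/C(C)=C/C=C/C(C)=C/C=C/C=C(C)/C=C/C=C(\CO)C(=O)CC1=C(C)C[C@@H](O)CC1(C)C | target

**Step count and risks**
Total step count: 23. Longest linear sequence: 15 steps (steps 1–13, 22, 23).

Most likely to fail:

Step 5 (key cyclisation). Possible failures are incomplete chair control (the 3',6'-cis epimer), proton loss toward the exocyclic or conjugated olefin, acid-induced loss of the silyl ether, and ionisation of the allylic C3'–O bond once the 4',5'-olefin exists. The fallback replaces proton initiation by a soft electrophile, sets out from 7 and comes back at 8. Treatment of 7 with Hg(OTf)2·PhNMe2 in CH3NO2 at −20 °C (mercuricyclisation; only the 1,1-disubstituted olefin binds the mercury salt and the amine buffers the acid), then aqueous NaCl, should give methyl (1S,4R)-6-[(chloromercurio)methyl]-2,6-dimethyl-4-(triisopropylsilyloxy)cyclohex-2-ene-1-carboxylate F1. Reductive demercuration with NaBH4/NaOH should then turn CH2HgCl into the second C1' methyl and return 8.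

Step 21 (furan opening). Possible failures are a competing ene reaction of singlet oxygen with the tetrasubstituted ring-B olefin, over-oxidation of the enedione, and incomplete Z to E equilibration. The fallback sets out from 28 and comes back at 31 through 30. Anodic 2,5-dimethoxylation of the furan (graphite anode, Et4NOTs, CH3OH, −10 °C, potential kept below that of the ring-B olefin) should give 2,5-dimethoxy-2,5-dihydrofuran acetal F5 as an isolable stereoisomer mixture. Mild hydrolysis (pyridinium tosylate, acetone/H2O) should release 30, which iodine equilibrates to 31.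

Step 13 (C25 phosphonium salt). Possible failures are elimination from the polyenyl cation toward retro-type polyenes, loss of the allylic silyl ether and E/Z scrambling. The fallback reverses the roles of the last olefination, sets out from 31 (using 15 directly) and comes back at 32, bypassing 16 and 17. Chemoselective reduction of the aldehyde of 31 (NaBH4, EtOH/CH2Cl2, −78 °C) should give (3E)-3-[(tert-butyldimethylsilyloxy)methyl]-5-hydroxy-1-[(4R)-4-(tert-butyldimethylsilyloxy)-2,6,6-trimethylcyclohex-1-en-1-yl]pent-3-en-2-one F2. An Appel reaction (CBr4, PPh3) should give the corresponding allylic bromide F3, and PPh3 in CH3CN the phosphonium bromide F4. Its vinylogous acyl-stabilised ylide should condense E-selectively with aldehyde 15 (1,2-epoxybutane, EtOH, 75 °C) to give 32.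

Further compounds
F1 | step 5 | methyl (1S,4R)-6-[(chloromercurio)methyl]-2,6-dimethyl-4-(triisopropylsilyloxy)cyclohex-2-ene-1-carboxylate (C6 epimers) | CC1=C[C@H](O[Si](C(C)C)(C(C)C)C(C)C)CC(C)(C[Hg]Cl)[C@H]1C(=O)OC
F2 | step 13 | (3E)-3-[(tert-butyldimethylsilyloxy)methyl]-5-hydroxy-1-[(4R)-4-(tert-butyldimethylsilyloxy)-2,6,6-trimethylcyclohex-1-en-1-yl]pent-3-en-2-one | OC/C=C(\CO[Si](C)(C)C(C)(C)C)C(=O)CC1=C(C)C[C@@H](O[Si](C)(C)C(C)(C)C)CC1(C)C
F3 | step 13 | (3E)-5-bromo-3-[(tert-butyldimethylsilyloxy)methyl]-1-[(4R)-4-(tert-butyldimethylsilyloxy)-2,6,6-trimethylcyclohex-1-en-1-yl]pent-3-en-2-one | BrC/C=C(\CO[Si](C)(C)C(C)(C)C)C(=O)CC1=C(C)C[C@@H](O[Si](C)(C)C(C)(C)C)CC1(C)C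
F4 | step 13 | [(2E)-3-[(tert-butyldimethylsilyloxy)methyl]-5-[(4R)-4-(tert-butyldimethylsilyloxy)-2,6,6-trimethylcyclohex-1-en-1-yl]-4-oxopent-2-en-1-yl]triphenylphosphonium bromide | [Br-].c1ccccc1[P+](c1ccccc1)(c1ccccc1)C/C=C(\CO[Si](C)(C)C(C)(C)C)C(=O)CC1=C(C)C[C@@H](O[Si](C)(C)C(C)(C)C)CC1(C)C
F5 | step 21 | 3-[(tert-butyldimethylsilyloxy)methyl]-2-{[(4R)-4-(tert-butyldimethylsilyloxy)-2,6,6-trimethylcyclohex-1-en-1-yl]methyl}-2,5-dimethoxy-2,5-dihydrofuran (stereoisomer mixture) | COC1C=C(CO[Si](C)(C)C(C)(C)C)C(CC2=C(C)C[C@@H](O[Si](C)(C)C(C)(C)C)CC2(C)C)(OC)O1
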